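**Plan**

1. Retrosynthesis: the silyl groups are removed and both prenyl groups are traced to allyl groups (cross-metathesis). The C4 ketone is traced to a carbinol and the O1–C2 ether bond is cut (Mitsunobu), leaving an acyclic 1,3-diol. That diol comes from an oxetane, which is cut at C3–C4 and O–C2 into a ring-A aldehyde and a ring-B silyl enol ether.
2. Enabling feature: in ring C every carbon of the C2–C3–C4 chain bears oxygen. C4 is a carbonyl on ring A, C3 a fully substituted carbinol carrying ring B, C2 a CH2 on the phenolic O1. The C3–C4 bond plus one C2–O bond therefore map onto an aldehyde C=O and an enol-ether C=C in a [2+2] photocycloaddition.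
3. Forward order: rings A and B are made separately, each allyl group placed by a Claisen rearrangement. They are joined through the oxetane (first new ring), ring C follows by oxetane opening and etherification, then oxidation, metathesis and desilylation.
4. O1 cannot displace the oxetane oxygen at C2 directly, because that would be a six-membered endocyclic substitution. The oxygen transposition is therefore split into a phenoxide-driven benzylic ring opening (o-quinone methide, water adds at C4) and a separate O1–C2 closure.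
5. Stereochemistry: C3 is created in the photocycloaddition. A (1S,4R)-camphanoyl ester on O1 makes its two epimers diastereomers, and the 3R series is separated there. C3 has no α-hydrogen afterwards and cannot epimerise; C4 is transient and erased by oxidation.

Key step: step 11

Assumption: (1S)-(−)-camphanic chloride is taken as the (1S,4R) acid chloride, and the C3-epimeric camphanates formed in step 11 are taken to be separable and assignable by X-ray diffraction against the camphanoyl group; no facial induction by the auxiliary is presupposed.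

**Ring A**

Step 1
Reactants: 1 2,4,6-trihydroxybenzaldehyde
Product: 2 2,6-dihydroxy-4-(triisopropylsilyloxy)benzaldehyde
Conditions: iPr3SiCl (1.05 equiv), imidazole, DMF, 0 °C
Reagents that add atoms: triisopropylsilyl chloride, CC(C)[Si](Cl)(C(C)C)C(C)C
Why: Selective phenol silylation; the 4-OH is the most acidic and the only one not hydrogen-bonded to the formyl group, so one equivalent of the bulky chlorosilane should take it first.

Step 2
Reactants: 2 2,6-dihydroxy-4-(triisopropylsilyloxy)benzaldehyde
Product: 3 2-(allyloxy)-6-hydroxy-4-(triisopropylsilyloxy)benzaldehyde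
Conditions: allyl alcohol (1.05 equiv), PPh3, DIAD, THF, 0 °C to rt
Reagents that add atoms: allyl alcohol, C=CCO
Why: Mitsunobu etherification of one of two equivalent chelated phenols; the remaining hydroxyl is then more hindered and more strongly hydrogen-bonded, which should stop the reaction at the monoether under neutral conditions that spare the aryl silyl ether.

Step 3
Reactants: 3 2-(allyloxy)-6-hydroxy-4-(triisopropylsilyloxy)benzaldehyde
Product: 4 3-(allyloxy)-2-formyl-5-(triisopropylsilyloxy)phenyl (1S,4R)-camphanate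
Conditions: (1S,4R)-camphanoyl chloride, Et3N, DMAP (cat.), CH2Cl2, 0 °C to rt
Reagents that add atoms: (1S,4R)-camphanoyl chloride, ClC(=O)[C@@]12CC[C@@](C)(C(=O)O1)C2(C)C
Why: DMAP-catalysed acylation of the remaining phenol puts on the future O1 an ester that is orthogonal to silyl ethers, has no α-hydrogen and carries the resolving stereocentres.

Step 4
Reactants: 4 3-(allyloxy)-2-formyl-5-(triisopropylsilyloxy)phenyl (1S,4R)-camphanate
Product: 5 4-allyl-2-formyl-3-hydroxy-5-(triisopropylsilyloxy)phenyl (1S,4R)-camphanate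
Conditions: PhNEt2, 190 °C
Reagents that add atoms: none
Why: Aromatic Claisen rearrangement; the allyl group can shift only to the one free ortho carbon (the other carries the formyl group), which places it between the future O5 and O7 and frees the O5 phenol, so the two ortho oxygens are told apart without a selective protection.

Step 5
Reactants: 5 4-allyl-2-formyl-3-hydroxy-5-(triisopropylsilyloxy)phenyl (1S,4R)-camphanate
Product: 6 ring-A aldehyde, 4-allyl-2-formyl-3,5-bis(triisopropylsilyloxy)phenyl (1S,4R)-camphanate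
Conditions: iPr3SiOTf, 2,6-lutidine, CH2Cl2, 0 °C to rt
Reagents that add atoms: triisopropylsilyl triflate, CC(C)[Si](OS(=O)(=O)C(F)(F)F)(C(C)C)C(C)C
Why: Silylation of a hindered, chelated phenol with a silyl triflate and a non-nucleophilic base; aldehyde and aryl ester are inert to these conditions.

**Ring B**

Step 6
Reactants: 7 2,4-dihydroxyacetophenone
Product: 8 4-(allyloxy)-2-hydroxyacetophenone
Conditions: allyl bromide, K2CO3, acetone, reflux
Reagents that add atoms: allyl bromide, C=CCBr
Why: Williamson etherification; the 4-OH reacts while the 2-OH is held in a hydrogen bond to the acetyl group.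

Step 7
Reactants: 8 4-(allyloxy)-2-hydroxyacetophenone
Product: 9 3-allyl-2,4-dihydroxyacetophenone
Conditions: PhNEt2, 200 °C
Reagents that add atoms: none
Why: Aromatic Claisen rearrangement; with the 2-OH chelated to the acetyl group the shift is known to favour C3, between the two oxygens, and any C5 isomer is removed at this stage.

Step 8
Reactants: 9 3-allyl-2,4-dihydroxyacetophenone
Product: 10 3-allyl-2-hydroxy-4-(triisopropylsilyloxy)acetophenone
Conditions: iPr3SiCl, imidazole, DMF, rt
Reagents that add atoms: triisopropylsilyl chloride, CC(C)[Si](Cl)(C(C)C)C(C)C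
Why: Selective silylation of the unchelated 4-OH; the 2-OH is hydrogen-bonded and flanked by allyl and acetyl.

Step 9
Reactants: 10 3-allyl-2-hydroxy-4-(triisopropylsilyloxy)acetophenone
Product: 11 3-allyl-2-methoxy-4-(triisopropylsilyloxy)acetophenone
Conditions: MeI, K2CO3, acetone, 50 °C
Reagents that add atoms: iodomethane, CI
Why: Williamson methylation of the chelated phenol; an aryl triisopropylsilyl ether should tolerate carbonate in dry acetone.

Step 10
Reactants: 11 3-allyl-2-methoxy-4-(triisopropylsilyloxy)acetophenone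
Product: 12 ring-B enol ether, 1-[3-allyl-2-methoxy-4-(triisopropylsilyloxy)phenyl]-1-(triethylsilyloxy)ethene
Conditions: Et3SiOTf, Et3N, CH2Cl2, 0 °C
Reagents that add atoms: triethylsilyl triflate, CC[Si](CC)(CC)OS(=O)(=O)C(F)(F)F
Why: Soft enolisation of a methyl ketone with only one enolisable position; triethylsilyl is chosen so that the C3 silyl ether outlasts steps 12 to 15.

**Union and ring C**

Step 11
Reactants: 6 ring-A aldehyde, 4-allyl-2-formyl-3,5-bis(triisopropylsilyloxy)phenyl (1S,4R)-camphanate; 12 ring-B enol ether, 1-[3-allyl-2-methoxy-4-(triisopropylsilyloxy)phenyl]-1-(triethylsilyloxy)ethene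
Product: 13 (2R,3R)-2-[3-allyl-6-((1S,4R)-camphanoyloxy)-2,4-bis(triisopropylsilyloxy)phenyl]-3-[3-allyl-2-methoxy-4-(triisopropylsilyloxy)phenyl]-3-(triethylsilyloxy)oxetane
Conditions: hν (366 nm), 12 (3 equiv), degassed benzene, 10 °C; separation of the C3 epimers on Et3N-washed silica or by crystallisation
Reagents that add atoms: none
Why: Excitation of the aldehyde n,π* band and intersystem crossing give a triplet whose electrophilic oxygen bonds to the unsubstituted CH2 terminus of the electron-rich enol ether, leaving a 1,4-biradical with one centre at benzylic C4 and the other at C3, where silyloxy and ring B stabilise it; after spin inversion the two centres couple to form C3–C4. The closest known reaction type is the Paternò–Büchi reaction of aromatic aldehydes with silyl enol ethers, which gives 3-silyloxyoxetanes with this regiochemistry. The oxetane closes by a stepwise [2+2] cycloaddition, O–C2 first and C3–C4 last by radical recombination of the 1,4-biradical. C3 arises from a planar radical, so both epimers are expected; the camphanoyl ester on O1, ortho to the reacting carbon, makes them diastereomers, the 3R series is collected, and any facial bias from the auxiliary is a bonus. C4 should form mainly with ring A trans to ring B, as in the known simple diastereoselectivity, and both C4 epimers of the 3R series can be pooled because step 14 erases this centre. Preference for the enol ether over the allyl groups rests on the much faster reaction of triplet carbonyls with electron-rich enol ethers than with monosubstituted alkenes, which is why the prenyl groups are carried as allyl groups; hydrogen abstraction and excited-state proton transfer are closed off because the ortho substituents are an ester without α-hydrogen and a silyl ether.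

Step 12
Reactants: 13 (2R,3R)-2-[3-allyl-6-((1S,4R)-camphanoyloxy)-2,4-bis(triisopropylsilyloxy)phenyl]-3-[3-allyl-2-methoxy-4-(triisopropylsilyloxy)phenyl]-3-(triethylsilyloxy)oxetane
Product: 16 (2R)-1-[3-allyl-6-hydroxy-2,4-bis(triisopropylsilyloxy)phenyl]-2-[3-allyl-2-methoxy-4-(triisopropylsilyloxy)phenyl]-2-(triethylsilyloxy)propane-1,3-diol (both C1 epimers), via oxetanyl phenol 14 (not isolated), via o-quinone methide 15 (not isolated)
Conditions: LiOH·H2O, THF/H2O (4:1), 0 °C to rt; then aq NH4Cl; crude product used directly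
Reagents that add atoms: water, O (delivered as hydroxide)
Why: Proposed new method: hydroxide cleaves the aryl camphanate and the phenoxide, assisted by the O5 and O7 silyloxy donors, should expel the strained benzylic oxetane oxygen to give an o-quinone methide that adds water at C4, the aqueous medium protonating the primary alkoxide before it can fragment or take over the silyl group; the closest known reaction type is the base- or fluoride-triggered generation of o-quinone methides from o-hydroxybenzyl esters, ethers and ammonium salts followed by 1,4-addition of water.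

Step 13
Reactants: 16 (2R)-1-[3-allyl-6-hydroxy-2,4-bis(triisopropylsilyloxy)phenyl]-2-[3-allyl-2-methoxy-4-(triisopropylsilyloxy)phenyl]-2-(triethylsilyloxy)propane-1,3-diol
Product: 17 (3R)-6-allyl-3-[3-allyl-2-methoxy-4-(triisopropylsilyloxy)phenyl]-3-(triethylsilyloxy)-5,7-bis(triisopropylsilyloxy)chroman-4-ol (both C4 epimers)
Conditions: PPh3, DIAD, THF, 0 °C to rt
Reagents that add atoms: none
Why: Mitsunobu etherification; the betaine is protonated by the only free phenol (O1) and activates the primary alcohol in preference to the secondary benzylic one, which is flanked by the quaternary C3 and a doubly ortho-substituted ring, and the phenoxide closes ring C by 6-exo-tet displacement without touching C3.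

Step 14
Reactants: 17 (3R)-6-allyl-3-[3-allyl-2-methoxy-4-(triisopropylsilyloxy)phenyl]-3-(triethylsilyloxy)-5,7-bis(triisopropylsilyloxy)chroman-4-ol
Product: 18 (3R)-6-allyl-3-[3-allyl-2-methoxy-4-(triisopropylsilyloxy)phenyl]-3-(triethylsilyloxy)-5,7-bis(triisopropylsilyloxy)chroman-4-one
Conditions: Dess–Martin periodinane, pyridine, CH2Cl2, 0 °C to rt
Reagents that add atoms: none
Why: Dess–Martin oxidation of the only free hydroxyl; both C4 epimers converge on one ketone, and C3, fully substituted, cannot epimerise.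

Step 15
Reactants: 18 (3R)-6-allyl-3-[3-allyl-2-methoxy-4-(triisopropylsilyloxy)phenyl]-3-(triethylsilyloxy)-5,7-bis(triisopropylsilyloxy)chroman-4-one
Product: 19 (3R)-3-[2-methoxy-3-(3-methylbut-2-enyl)-4-(triisopropylsilyloxy)phenyl]-6-(3-methylbut-2-enyl)-3-(triethylsilyloxy)-5,7-bis(triisopropylsilyloxy)chroman-4-one
Conditions: second-generation Grubbs catalyst (H2IMes)(PCy3)Cl2Ru=CHPh (10 mol%), 2-methyl-2-butene/CH2Cl2, 40 °C, sealed tube
Reagents that add atoms: 2-methyl-2-butene, CC=C(C)C
Why: Olefin cross-metathesis of both terminal allyl groups with excess 2-methyl-2-butene, a standard way to turn aryl allyl into aryl prenyl groups; no free hydroxyl is present.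

Step 16
Reactants: 19 (3R)-3-[2-methoxy-3-(3-methylbut-2-enyl)-4-(triisopropylsilyloxy)phenyl]-6-(3-methylbut-2-enyl)-3-(triethylsilyloxy)-5,7-bis(triisopropylsilyloxy)chroman-4-one
Product: 20 (3R)-3,5,7-trihydroxy-3-[4-hydroxy-2-methoxy-3-(3-methylbut-2-enyl)phenyl]-6-(3-methylbut-2-enyl)chroman-4-one (target)
Conditions: Bu4NF (4.5 equiv), AcOH (4.5 equiv), THF, 0 °C
Reagents that add atoms: none
Why: Fluoride desilylation of three aryl silyl ethers and the tertiary triethylsilyl ether; the acetic acid buffer avoids both strongly basic phenoxide conditions and the acid that would dehydrate the 3-hydroxyisoflavanone or cyclise prenyl onto a phenol.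

**Compound list**

1 | 2,4,6-trihydroxybenzaldehyde | O=Cc1c(O)cc(O)cc1O | starting material
2 | 2,6-dihydroxy-4-(triisopropylsilyloxy)benzaldehyde | O=Cc1c(O)cc(O[Si](C(C)C)(C(C)C)C(C)C)cc1O | intermediate
3 | 2-(allyloxy)-6-hydroxy-4-(triisopropylsilyloxy)benzaldehyde | O=Cc1c(OCC=C)cc(O[Si](C(C)C)(C(C)C)C(C)C)cc1O | intermediate
4 | 3-(allyloxy)-2-formyl-5-(triisopropylsilyloxy)phenyl (1S,4R)-4,7,7-trimethyl-3-oxo-2-oxabicyclo[2.2.1]heptane-1-carboxylate (camphanate) | O=Cc1c(OCC=C)cc(O[Si](C(C)C)(C(C)C)C(C)C)cc1OC(=O)[C@@]23CC[C@@](C)(C(=O)O2)C3(C)C | intermediate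
5 | 4-allyl-2-formyl-3-hydroxy-5-(triisopropylsilyloxy)phenyl (1S,4R)-camphanate | O=Cc1c(O)c(CC=C)c(O[Si](C(C)C)(C(C)C)C(C)C)cc1OC(=O)[C@@]23CC[C@@](C)(C(=O)O2)C3(C)C | intermediate
6 | ring-A aldehyde, 4-allyl-2-formyl-3,5-bis(triisopropylsilyloxy)phenyl (1S,4R)-camphanate | O=Cc1c(O[Si](C(C)C)(C(C)C)C(C)C)c(CC=C)c(O[Si](C(C)C)(C(C)C)C(C)C)cc1OC(=O)[C@@]23CC[C@@](C)(C(=O)O2)C3(C)C | intermediate
7 | 2,4-dihydroxyacetophenone | CC(=O)c1ccc(O)cc1O | starting material
8 | 4-(allyloxy)-2-hydroxyacetophenone | CC(=O)c1ccc(OCC=C)cc1O | intermediate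
9 | 3-allyl-2,4-dihydroxyacetophenone | CC(=O)c1ccc(O)c(CC=C)c1O | intermediate
10 | 3-allyl-2-hydroxy-4-(triisopropylsilyloxy)acetophenone | CC(=O)c1ccc(O[Si](C(C)C)(C(C)C)C(C)C)c(CC=C)c1O | intermediate
11 | 3-allyl-2-methoxy-4-(triisopropylsilyloxy)acetophenone | CC(=O)c1ccc(O[Si](C(C)C)(C(C)C)C(C)C)c(CC=C)c1OC | intermediate
12 | ring-B enol ether, 1-[3-allyl-2-methoxy-4-(triisopropylsilyloxy)phenyl]-1-(triethylsilyloxy)ethene | C=C(O[Si](CC)(CC)CC)c1ccc(O[Si](C(C)C)(C(C)C)C(C)C)c(CC=C)c1OC | intermediate
13 | (2R,3R)-2-[3-allyl-6-((1S,4R)-camphanoyloxy)-2,4-bis(triisopropylsilyloxy)phenyl]-3-[3-allyl-2-methoxy-4-(triisopropylsilyloxy)phenyl]-3-(triethylsilyloxy)oxetane; oxetane C3 is C3 of the target, oxetane C2 is the transient C4 | COc1c([C@@]2(O[Si](CC)(CC)CC)CO[C@@H]2c3c(OC(=O)[C@@]45CC[C@@](C)(C(=O)O4)C5(C)C)cc(O[Si](C(C)C)(C(C)C)C(C)C)c(CC=C)c3O[Si](C(C)C)(C(C)C)C(C)C)ccc(O[Si](C(C)C)(C(C)C)C(C)C)c1CC=C | intermediate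
14 | oxetanyl phenol, 13 without the camphanoyl group (free O1–H), not isolated | COc1c([C@@]2(O[Si](CC)(CC)CC)CO[C@@H]2c3c(O)cc(O[Si](C(C)C)(C(C)C)C(C)C)c(CC=C)c3O[Si](C(C)C)(C(C)C)C(C)C)ccc(O[Si](C(C)C)(C(C)C)C(C)C)c1CC=C | intermediate
15 | o-quinone methide, ring A as 6-alkylidenecyclohexa-2,4-dienone with exocyclic C4=C4a, C3 (R) bearing CH2OH, triethylsilyloxy and ring B; alkene geometry open; not isolated | O=C1C=C(O[Si](C(C)C)(C(C)C)C(C)C)C(CC=C)=C(O[Si](C(C)C)(C(C)C)C(C)C)C1=C[C@@](CO)(O[Si](CC)(CC)CC)c1ccc(O[Si](C(C)C)(C(C)C)C(C)C)c(CC=C)c1OC | intermediate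
16 | (2R)-1-[3-allyl-6-hydroxy-2,4-bis(triisopropylsilyloxy)phenyl]-2-[3-allyl-2-methoxy-4-(triisopropylsilyloxy)phenyl]-2-(triethylsilyloxy)propane-1,3-diol, C1 epimer mixture | COc1c([C@@](O[Si](CC)(CC)CC)(CO)C(O)c2c(O)cc(O[Si](C(C)C)(C(C)C)C(C)C)c(CC=C)c2O[Si](C(C)C)(C(C)C)C(C)C)ccc(O[Si](C(C)C)(C(C)C)C(C)C)c1CC=C | intermediate
17 | (3R)-6-allyl-3-[3-allyl-2-methoxy-4-(triisopropylsilyloxy)phenyl]-3-(triethylsilyloxy)-5,7-bis(triisopropylsilyloxy)chroman-4-ol, C4 epimer mixture | COc1c([C@@]2(O[Si](CC)(CC)CC)COc3cc(O[Si](C(C)C)(C(C)C)C(C)C)c(CC=C)c(O[Si](C(C)C)(C(C)C)C(C)C)c3C2O)ccc(O[Si](C(C)C)(C(C)C)C(C)C)c1CC=C | intermediate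
18 | (3R)-6-allyl-3-[3-allyl-2-methoxy-4-(triisopropylsilyloxy)phenyl]-3-(triethylsilyloxy)-5,7-bis(triisopropylsilyloxy)chroman-4-one | COc1c([C@@]2(O[Si](CC)(CC)CC)COc3cc(O[Si](C(C)C)(C(C)C)C(C)C)c(CC=C)c(O[Si](C(C)C)(C(C)C)C(C)C)c3C2=O)ccc(O[Si](C(C)C)(C(C)C)C(C)C)c1CC=C | intermediate
19 | (3R)-3-[2-methoxy-3-(3-methylbut-2-enyl)-4-(triisopropylsilyloxy)phenyl]-6-(3-methylbut-2-enyl)-3-(triethylsilyloxy)-5,7-bis(triisopropylsilyloxy)chroman-4-one | COc1c([C@@]2(O[Si](CC)(CC)CC)COc3cc(O[Si](C(C)C)(C(C)C)C(C)C)c(CC=C(C)C)c(O[Si](C(C)C)(C(C)C)C(C)C)c3C2=O)ccc(O[Si](C(C)C)(C(C)C)C(C)C)c1CC=C(C)C | intermediate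
20 | (3R)-3,5,7-trihydroxy-3-[4-hydroxy-2-methoxy-3-(3-methylbut-2-enyl)phenyl]-6-(3-methylbut-2-enyl)chroman-4-one | COc1c([C@@]2(O)COc3cc(O)c(CC=C(C)C)c(O)c3C2=O)ccc(O)c1CC=C(C)C | target

**Step count**

Total: 16 steps. Longest linear sequence: 11 steps (steps 1–5 and 11–16; the ring-B branch, steps 6–10 and 11–16, is equally long).

**Steps most likely to fail**

1. Step 12 (labelled "Proposed new method:"). What may go wrong: the phenoxide may not expel the oxetane oxygen at a useful rate; the primary alkoxide may fragment with loss of formaldehyde or take the triethylsilyl group from O3 before it is protonated; ring B may migrate to the quinone methide carbon in competition with hydration. Fallback with known chemistry, from oxetane 13 back to chromanol 17: the benzylic C–O bond would be hydrolysed under mild acid catalysis (pyridinium p-toluenesulfonate, THF/H2O, 0 °C) with O1 still acylated, the known acid-catalysed opening of 2-aryloxetanes at the benzylic carbon, to give the camphanate diol F1. Tosylation of its primary hydroxyl (TsCl, pyridine, 0 °C) would give the primary tosylate F2. LiOH in THF/H2O would then remove the camphanate, and the phenoxide would displace the tosylate in a 6-exo-tet Williamson closure, arriving at 17 and making step 13 unnecessary.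

2. Step 11. What may go wrong: the triplet of the donor-substituted aldehyde may be deactivated by energy transfer to the styrene-like enol ether or by a low-lying π,π* state, so that little oxetane forms; the C3-epimeric camphanates may not separate. Fallback without photochemistry, from ketone 11 and aldehyde 6 back to chromanone 18: ketone 11 would be converted (KN(SiMe3)2, PhNTf2, THF, −78 °C) into the enol triflate F3, which would be added to aldehyde 6 by Nozaki–Hiyama–Kishi coupling (CrCl2, catalytic NiCl2, DMF) to give the allylic alcohol F4. Dess–Martin oxidation would give the enone F5. LiOH in THF/H2O would cleave the camphanate and the phenoxide would close ring C by 6-endo-trig oxa-Michael addition to the racemic isoflavanone F6. Hydroxylation of its potassium enolate (KN(SiMe3)2, THF, −78 °C) with an enantiopure (camphorsulfonyl)oxaziridine, the antipode being chosen to deliver 3R, would give the tertiary alcohol F7. Silylation (Et3SiOTf, 2,6-lutidine) would return to the route at 18.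

3. Step 13. What may go wrong: displacement at the neopentyl-type CH2 may be slow, so that activation of the benzylic hydroxyl, re-closure to an oxetane or intermolecular etherification takes over. Fallback that oxidises before closing, from triol 16 back to chromanone 18: MnO2 in CH2Cl2 would oxidise only the benzylic carbinol to the hydroxy ketone F8. MsCl and Et3N at −20 °C would sulfonylate the primary alcohol, while the phenol is held in a hydrogen bond to the new ketone, to give the mesylate F9. K2CO3 in acetone would close ring C by phenoxide displacement, arriving at 18 and making step 14 unnecessary.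

**Further compounds**

F1 | step 12 | 4-allyl-2-[(2R)-1,3-dihydroxy-2-[3-allyl-2-methoxy-4-(triisopropylsilyloxy)phenyl]-2-(triethylsilyloxy)propyl]-3,5-bis(triisopropylsilyloxy)phenyl (1S,4R)-camphanate, C1 epimer mixture | COc1c([C@@](O[Si](CC)(CC)CC)(CO)C(O)c2c(OC(=O)[C@@]34CC[C@@](C)(C(=O)O3)C4(C)C)cc(O[Si](C(C)C)(C(C)C)C(C)C)c(CC=C)c2O[Si](C(C)C)(C(C)C)C(C)C)ccc(O[Si](C(C)C)(C(C)C)C(C)C)c1CC=C
F2 | step 12 | primary p-toluenesulfonate of F1 | COc1c([C@@](O[Si](CC)(CC)CC)(COS(=O)(=O)c5ccc(C)cc5)C(O)c2c(OC(=O)[C@@]34CC[C@@](C)(C(=O)O3)C4(C)C)cc(O[Si](C(C)C)(C(C)C)C(C)C)c(CC=C)c2O[Si](C(C)C)(C(C)C)C(C)C)ccc(O[Si](C(C)C)(C(C)C)C(C)C)c1CC=C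
F3 | step 11 | 1-[3-allyl-2-methoxy-4-(triisopropylsilyloxy)phenyl]vinyl trifluoromethanesulfonate | C=C(OS(=O)(=O)C(F)(F)F)c1ccc(O[Si](C(C)C)(C(C)C)C(C)C)c(CC=C)c1OC
F4 | step 11 | 4-allyl-2-[1-hydroxy-2-[3-allyl-2-methoxy-4-(triisopropylsilyloxy)phenyl]prop-2-enyl]-3,5-bis(triisopropylsilyloxy)phenyl (1S,4R)-camphanate, carbinol epimer mixture | C=C(C(O)c1c(O[Si](C(C)C)(C(C)C)C(C)C)c(CC=C)c(O[Si](C(C)C)(C(C)C)C(C)C)cc1OC(=O)[C@@]23CC[C@@](C)(C(=O)O2)C3(C)C)c1ccc(O[Si](C(C)C)(C(C)C)C(C)C)c(CC=C)c1OC
F5 | step 11 | 4-allyl-2-[2-[3-allyl-2-methoxy-4-(triisopropylsilyloxy)phenyl]prop-2-enoyl]-3,5-bis(triisopropylsilyloxy)phenyl (1S,4R)-camphanate | C=C(C(=O)c1c(O[Si](C(C)C)(C(C)C)C(C)C)c(CC=C)c(O[Si](C(C)C)(C(C)C)C(C)C)cc1OC(=O)[C@@]23CC[C@@](C)(C(=O)O2)C3(C)C)c1ccc(O[Si](C(C)C)(C(C)C)C(C)C)c(CC=C)c1OC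
F6 | step 11 | racemic 6-allyl-3-[3-allyl-2-methoxy-4-(triisopropylsilyloxy)phenyl]-5,7-bis(triisopropylsilyloxy)chroman-4-one | COc1c(C2COc3cc(O[Si](C(C)C)(C(C)C)C(C)C)c(CC=C)c(O[Si](C(C)C)(C(C)C)C(C)C)c3C2=O)ccc(O[Si](C(C)C)(C(C)C)C(C)C)c1CC=C
F7 | step 11 | (3R)-6-allyl-3-[3-allyl-2-methoxy-4-(triisopropylsilyloxy)phenyl]-3-hydroxy-5,7-bis(triisopropylsilyloxy)chroman-4-one | COc1c([C@@]2(O)COc3cc(O[Si](C(C)C)(C(C)C)C(C)C)c(CC=C)c(O[Si](C(C)C)(C(C)C)C(C)C)c3C2=O)ccc(O[Si](C(C)C)(C(C)C)C(C)C)c1CC=C
F8 | step 13 | (2R)-1-[3-allyl-6-hydroxy-2,4-bis(triisopropylsilyloxy)phenyl]-2-[3-allyl-2-methoxy-4-(triisopropylsilyloxy)phenyl]-3-hydroxy-2-(triethylsilyloxy)propan-1-one | COc1c([C@@](O[Si](CC)(CC)CC)(CO)C(=O)c2c(O)cc(O[Si](C(C)C)(C(C)C)C(C)C)c(CC=C)c2O[Si](C(C)C)(C(C)C)C(C)C)ccc(O[Si](C(C)C)(C(C)C)C(C)C)c1CC=C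
F9 | step 13 | primary methanesulfonate of F8 | COc1c([C@@](O[Si](CC)(CC)CC)(COS(C)(=O)=O)C(=O)c2c(O)cc(O[Si](C(C)C)(C(C)C)C(C)C)c(CC=C)c2O[Si](C(C)C)(C(C)C)C(C)C)ccc(O[Si](C(C)C)(C(C)C)C(C)C)c1CC=C
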